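(All runs were computed with made-up constants; scatter was added.)

If you repeat this run, in which starting material turns into target and its isomer with a little protic impurity present, add the two products at each late sample and watch what falls short of the charge.

| flask | starting material | protic impurity | remark | time |
|---|---|---|---|---|
| elm | 0.050 M | 2 mM | run made earlier |  |
| alder | 0.20 M | 2 mM | run made earlier |  |
| flask | 0.10 M | 2.00 mM |  | 8.0 min |

| run | time / min | isomer of the product / % | target / % |
|---|---|---|---|
| elm | 0.833 | 24.6 | 40.4 |
| elm | 1.33 | 32.0 | 44.4 |
| elm | 2.50 | 43.0 | 43.4 |
| elm | 5.00 | 46.6 | 44.0 |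
| elm | 10.0 | 49.5 | 47.3 |
| alder | 2.00 | 43.6 | 44.1 |
| alder | 4.00 | 49.4 | 45.5 |
| alder | 6.00 | 51.8 | 45.5 |
| alder | 8.00 | 53.1 | 48.0 |
| alder | 10.0 | 49.8 | 46.3 |

(standard deviation of a reading: 1 percentage point)

- ratio of isomer of the product to target at 0.40 s
- ratio of isomer of the product to target at 8.0 min

At 10.0 min the elm run falls short by 3.2 percentage points, and its c(protic impurity)/c(starting material) is 0.0400. At the latest samples the target reads 47.3% in elm and 47.1% in alder, which the scatter of 1 point does not separate, while the isomer reads 49.5% against 51.4%.

So I reckon with two amounts, c(protic impurity) and c(starting material). I take their ratio, here 0.0200, as the part of the charge lost from the isomer side. The part of the charge ending as target, the target share, reads 47.2% as the mean of those readings. I treat this as kinetic control of a split. Counting the charge as target, isomer and that lost part, my end ratio is one minus the target share and that ratio, over the target share: 1.08 for this flask. The rule says nothing of 0.40 s, so I give no early figure.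

The forecast gives 0.3 at 0.40 s and 1.08 at 8.0 min, on other grounds: “it looks like a target⇌isomer equilibrium”.

The flask gives 0.00455 at 0.40 s and 1.07 at 8.0 min, so the forecast's early value is too high. In the flask at 8.00 min quenched substrate stands at 2.00% with protic impurity at 0%, and the target, at 46.7%, sits beside the carried share of 47.2%.

    starting material ⇌ other conformer (K = 17.9, k = 0.0654 s⁻¹)
    starting material → target (k = 0.0485 s⁻¹)
    other conformer → isomer of the product (k = 0.0169 s⁻¹)
    other conformer + protic impurity → quenched substrate (k = 29.7 M⁻¹ s⁻¹)
    starting material ⇌ dormant form (K = 1.60, k = 0.00527 s⁻¹)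

In the neighbour charged with 0.0080 M of protic impurity, the ratio of charges is 0.0800, and the target share gives 0.949. That flask computes to 0.964.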